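Side-chain carbons are numbered C1′ (ring-bound CH2) to C16′. The syn-8′,9′-diol is read as D-tartaric acid whose two carboxyl groups are exchanged in turn for alkenyl groups. Everything rests on the C9′–C10′ bond, from the carbinol carbon to the vinylic CH of the terminal dimethylheptadienyl unit. The key step, a nickel-electrocatalytic decarboxylative alkenylation, turns a dioxolane-4-carboxylic acid into the C9′ radical and joins it to (E)-1-iodo-2,6-dimethylhepta-1,5-diene. It exploits the vicinal O8′/O9′ pair: tied into a temporary acetonide ring, it lets the C8′ stereocentre force the new bond trans. The precursor already carries the C1′–C8′ chain and the quinone ring, masked as hydroquinone dimethyl ether.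

Key step: step 14

Remark: each N-hydroxyphthalimide ester is made and electrolysed crude in one operation, which is counted as one step; the aryl bromide 3 is made rather than assumed to be purchasable.

Step 1
Reactants: 1 4-methoxy-2-methylphenol
Product: 2 2-bromo-4-methoxy-6-methylphenol
Conditions: Br2 (1.0 equiv), CH2Cl2, 0 °C
Reagents that add atoms: bromine, BrBr
Why: Electrophilic aromatic bromination; the hydroxyl group is the strongest director and its only free ortho/para position is C6 (para is blocked by OMe, the other ortho by the methyl group).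

Step 2
Reactants: 2 2-bromo-4-methoxy-6-methylphenol
Product: 3 1-bromo-2,5-dimethoxy-3-methylbenzene
Conditions: MeI, K2CO3, acetone, reflux
Reagents that add atoms: iodomethane, CI
Why: Williamson ether synthesis; the phenoxide is O-methylated and nothing else in the molecule is nucleophilic.

Step 3
Reactants: 4 pent-3-yn-1-ol
Product: 5 5-bromopent-2-yne
Conditions: CBr4, PPh3, CH2Cl2, 0 °C
Reagents that add atoms: carbon tetrabromide, BrC(Br)(Br)Br
Why: Appel reaction converts the primary alcohol into the bromide under neutral conditions that leave the internal alkyne untouched.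

Step 4
Reactants: 5 5-bromopent-2-yne; 6 ethyl but-2-ynoate
Product: 10 ethyl (E)-3-methyloct-2-en-6-ynoate, via pent-3-yn-1-ylmagnesium bromide 7 (not isolated), via pent-3-yn-1-ylcopper 8 (not isolated), via alkenylcopper adduct 9 (not isolated)
Conditions: Mg, THF, rt; CuBr·SMe2 (1.05 equiv), THF, −78 °C; 6, −78 °C; sat. aq. NH4Cl, −78 °C
Reagents that add atoms: none
Why: Conjugate addition of an organocopper reagent to an acetylenic ester; syn-carbocupration at −78 °C and protonation with retention should place the new chain trans to the ester, which fixes the E geometry of C2′=C3′.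

Step 5
Reactants: 10 ethyl (E)-3-methyloct-2-en-6-ynoate
Product: 11 (E)-3-methyloct-2-en-6-yn-1-ol
Conditions: DIBAL-H (2.2 equiv), CH2Cl2, −78 °C; Rochelle salt work-up
Reagents that add atoms: none
Why: DIBAL-H 1,2-reduction of the α,β-unsaturated ester to the allylic alcohol; the isolated alkyne and the alkene geometry are unaffected at −78 °C.

Step 6
Reactants: 11 (E)-3-methyloct-2-en-6-yn-1-ol
Product: 12 (E)-1-bromo-3-methyloct-2-en-6-yne
Conditions: PBr3 (0.4 equiv), Et2O, 0 °C
Reagents that add atoms: phosphorus tribromide, BrP(Br)Br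
Why: PBr3 bromination of a primary allylic alcohol (SN2 on the phosphite ester) should retain regiochemistry and E geometry at 0 °C.

Step 7
Reactants: 3 1-bromo-2,5-dimethoxy-3-methylbenzene; 12 (E)-1-bromo-3-methyloct-2-en-6-yne
Product: 14 1-[(2E)-3-methyloct-2-en-6-yn-1-yl]-2,5-dimethoxy-3-methylbenzene, via arylmagnesium bromide 13 (not isolated)
Conditions: Mg, THF, 50 °C; then CuI (10 mol %), 12, THF, −20 °C → rt
Reagents that add atoms: none
Why: Copper-catalysed allylic substitution by an aryl Grignard reagent in the SN2 mode (γ-attack would have to build a quaternary centre), with retention of the E alkene; the internal alkyne is inert.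

Step 8
Reactants: 14 1-[(2E)-3-methyloct-2-en-6-yn-1-yl]-2,5-dimethoxy-3-methylbenzene
Product: 16 1-[(2E,6E)-7-iodo-3-methylocta-2,6-dien-1-yl]-2,5-dimethoxy-3-methylbenzene, via alkenylzirconocene chloride 15 (not isolated)
Conditions: Cp2Zr(H)Cl (1.5 equiv), THF, rt → 45 °C; then I2, THF, −20 °C
Reagents that add atoms: iodine, II
Why: Hydrozirconation with Schwartz's reagent (syn addition; equilibration with excess reagent puts zirconium on the methyl-bearing alkyne carbon) and iodinolysis with retention should give the (E)-2-iodoalk-2-ene; a minor regioisomeric iodide would be removed by chromatography.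

Step 9
Reactants: 17 dimethyl (4S,5S)-2,2-dimethyl-1,3-dioxolane-4,5-dicarboxylate (D-tartrate acetonide)
Product: 18 (4S,5S)-5-(methoxycarbonyl)-2,2-dimethyl-1,3-dioxolane-4-carboxylic acid
Conditions: KOH (1.0 equiv), MeOH, 0 °C → rt; then 1 M HCl
Reagents that add atoms: potassium hydroxide, [K+].[OH-]
Why: Partial saponification; one equivalent of hydroxide cleaves one ester and the resulting carboxylate slows attack on the second, without touching either stereocentre.

Step 10
Reactants: 18 (4S,5S)-5-(methoxycarbonyl)-2,2-dimethyl-1,3-dioxolane-4-carboxylic acid (2.5 equiv); 16 1-[(2E,6E)-7-iodo-3-methylocta-2,6-dien-1-yl]-2,5-dimethoxy-3-methylbenzene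
Product: 20 methyl (4S,5R)-5-[(2E,6E)-8-(2,5-dimethoxy-3-methylphenyl)-6-methylocta-2,6-dien-2-yl]-2,2-dimethyl-1,3-dioxolane-4-carboxylate, via N-acyloxyphthalimide 19 (not isolated)
Conditions: N-hydroxyphthalimide, DIC, DMAP (cat.), CH2Cl2, rt; then 16, NiCl2·6H2O (20 mol %), 2,2′-bipyridine (20 mol %), AgNO3 (0.3 equiv), DMF, (+)Mg/(−)RVC, constant current, rt
Reagents that add atoms: none
Why: Carbodiimide esterification to the redox-active ester, then Ni-electrocatalytic decarboxylative alkenylation; the dioxolan-4-yl radical is captured by alkenyl–nickel anti to the neighbouring CO2Me group, which sets C8′ (ring C5, R) trans to the ester with retention of the iodide's E geometry.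

Step 11
Reactants: 20 methyl (4S,5R)-5-[(2E,6E)-8-(2,5-dimethoxy-3-methylphenyl)-6-methylocta-2,6-dien-2-yl]-2,2-dimethyl-1,3-dioxolane-4-carboxylate
Product: 21 (4S,5R)-5-[(2E,6E)-8-(2,5-dimethoxy-3-methylphenyl)-6-methylocta-2,6-dien-2-yl]-2,2-dimethyl-1,3-dioxolane-4-carboxylic acid
Conditions: LiOH·H2O (3 equiv), THF/MeOH/H2O, 0 °C → rt; then 1 M HCl to pH 3, 0 °C
Reagents that add atoms: lithium hydroxide, [Li+].[OH-]
Why: Ester saponification; epimerisation α to the carboxylate is harmless because that centre (C9′) is erased and re-set in step 14, while C8′ is not acidic.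

Step 12
Reactants: 22 5-bromo-2-methylpent-2-ene
Product: 23 6-methylhept-5-en-1-yne
Conditions: lithium acetylide–ethylenediamine complex, DMSO, 10 °C → rt
Reagents that add atoms: lithium acetylide (ethylenediamine complex), [Li]C#C
Why: SN2 alkylation of lithium acetylide by a primary homoallylic bromide in a dipolar aprotic solvent.

Step 13
Reactants: 23 6-methylhept-5-en-1-yne
Product: 25 (E)-1-iodo-2,6-dimethylhepta-1,5-diene, via alkenyldimethylalane 24 (not isolated)
Conditions: Me3Al (2 equiv), Cp2ZrCl2 (0.25 equiv), CH2Cl2, 0 °C → rt; then I2, THF, −30 → 0 °C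
Reagents that add atoms: trimethylaluminium, C[Al](C)C; iodine, II
Why: Negishi zirconium-catalysed carboalumination (syn methylalumination, methyl to the internal carbon) and iodinolysis with retention give the (E)-alkenyl iodide; the trisubstituted alkene does not react.

Step 14
Reactants: 21 (4S,5R)-5-[(2E,6E)-8-(2,5-dimethoxy-3-methylphenyl)-6-methylocta-2,6-dien-2-yl]-2,2-dimethyl-1,3-dioxolane-4-carboxylic acid; 25 (E)-1-iodo-2,6-dimethylhepta-1,5-diene (2 equiv)
Product: 27 (4R,5R)-4-[(2E,6E)-8-(2,5-dimethoxy-3-methylphenyl)-6-methylocta-2,6-dien-2-yl]-5-[(1E)-2,6-dimethylhepta-1,5-dien-1-yl]-2,2-dimethyl-1,3-dioxolane, via N-acyloxyphthalimide 26 (not isolated)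
Conditions: N-hydroxyphthalimide, DIC, DMAP (cat.), CH2Cl2, rt; then 25, NiCl2·6H2O (20 mol %), 2,2′-bipyridine (20 mol %), AgNO3 (0.3 equiv), DMF, (+)Mg/(−)RVC, constant current (ca. 2.5–3 F/mol), rt
Reagents that add atoms: none
Why: Cathodically formed low-valent Ni(bpy) transfers an electron to the N-acyloxyphthalimide 26, which loses phthalimide anion and CO2 to give the dioxolan-4-yl (C9′) radical; oxidative addition of 25 gives an alkenyl–Ni(II) species that captures this radical, and reductive elimination from Ni(III) forms the C9′–C10′ bond while the sacrificial Mg anode supplies the electrons. The closest known reaction type is the Ni-catalysed decarboxylative alkenylation of α-alkoxy (tartrate acetonide) redox-active esters with alkenylzinc reagents or, under electrolysis, alkenyl halides. No ring is closed. The new stereocentre C9′ is controlled by the existing C8′ centre through the temporary dioxolane ring: the radical is captured on the face anti to the bulky C8′ alkenyl group, which should give the trans-(4R,5R) ring and hence the syn-diol, whatever the C9′ configuration of 21. The step needs trans diastereoselectivity, retention of the E geometry of 25 and chemoselectivity over three trisubstituted alkenes; the ring secures the first, stereoretentive oxidative addition and reductive elimination at nickel the second, and the third follows because the E-C6′=C7′ bond holds the remaining alkenes out of reach of any 5- or 6-membered radical cyclisation.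

Step 15
Reactants: 27 (4R,5R)-4-[(2E,6E)-8-(2,5-dimethoxy-3-methylphenyl)-6-methylocta-2,6-dien-2-yl]-5-[(1E)-2,6-dimethylhepta-1,5-dien-1-yl]-2,2-dimethyl-1,3-dioxolane
Product: 28 2-{(2E,6E)-7-[(4R,5R)-5-[(1E)-2,6-dimethylhepta-1,5-dien-1-yl]-2,2-dimethyl-1,3-dioxolan-4-yl]-3-methylocta-2,6-dien-1-yl}-6-methylcyclohexa-2,5-diene-1,4-dione
Conditions: (NH4)2Ce(NO3)6 (2.5 equiv), MeCN/H2O (3:1), 0 °C, 15 min
Reagents that add atoms: water, O
Why: Oxidative demethylation of a hydroquinone dimethyl ether by Ce(IV) (two one-electron oxidations, water adds at the ipso carbons, methanol leaves); it is fast at 0 °C on polyprenyl arenes, and the ketal keeps the diol away from Ce(IV) glycol cleavage.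

Step 16
Reactants: 28 2-{(2E,6E)-7-[(4R,5R)-5-[(1E)-2,6-dimethylhepta-1,5-dien-1-yl]-2,2-dimethyl-1,3-dioxolan-4-yl]-3-methylocta-2,6-dien-1-yl}-6-methylcyclohexa-2,5-diene-1,4-dione
Product: 29 2-[(2E,6E,8R,9R,10E)-8,9-dihydroxy-3,7,11,15-tetramethylhexadeca-2,6,10,14-tetraen-1-yl]-6-methylcyclohexa-2,5-diene-1,4-dione
Conditions: AcOH/H2O (4:1), 40 °C
Reagents that add atoms: none
Why: Acid-catalysed ketal hydrolysis through the 2-alkoxy-2-propyl cation; both diol C–O bonds stay intact, so the stereocentres are untouched, and the quinone is inert to dilute acid.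

Compound list
1 | 4-methoxy-2-methylphenol | COc1ccc(O)c(C)c1 | starting material
2 | 2-bromo-4-methoxy-6-methylphenol | COc1cc(C)c(O)c(Br)c1 | intermediate
3 | 1-bromo-2,5-dimethoxy-3-methylbenzene | COc1cc(C)c(OC)c(Br)c1 | intermediate
4 | pent-3-yn-1-ol | CC#CCCO | starting material
5 | 5-bromopent-2-yne | CC#CCCBr | intermediate
6 | ethyl but-2-ynoate | CC#CC(=O)OCC | starting material
7 | pent-3-yn-1-ylmagnesium bromide | CC#CCC[Mg]Br | intermediate (not isolated)
8 | pent-3-yn-1-ylcopper | CC#CCC[Cu] | intermediate (not isolated)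
9 | ethyl (Z)-2-cuprio-3-methyloct-2-en-6-ynoate (alkenylcopper adduct, Cu cis to the pentynyl chain) | CCOC(=O)/C([Cu])=C(\C)CCC#CC | intermediate (not isolated)
10 | ethyl (E)-3-methyloct-2-en-6-ynoate | CCOC(=O)/C=C(\C)CCC#CC | intermediate
11 | (E)-3-methyloct-2-en-6-yn-1-ol | OC/C=C(\C)CCC#CC | intermediate
12 | (E)-1-bromo-3-methyloct-2-en-6-yne | BrC/C=C(\C)CCC#CC | intermediate
13 | (2,5-dimethoxy-3-methylphenyl)magnesium bromide | COc1cc(C)c(OC)c([Mg]Br)c1 | intermediate (not isolated)
14 | 1-[(2E)-3-methyloct-2-en-6-yn-1-yl]-2,5-dimethoxy-3-methylbenzene | COc1cc(C)c(OC)c(C/C=C(\C)CCC#CC)c1 | intermediate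
15 | chlorobis(cyclopentadienyl)[(2E,6E)-8-(2,5-dimethoxy-3-methylphenyl)-6-methylocta-2,6-dien-2-yl]zirconium | Cl[Zr](C1C=CC=C1)(C1C=CC=C1)/C(C)=C/CC/C(C)=C/Cc1cc(OC)cc(C)c1OC | intermediate (not isolated)
16 | 1-[(2E,6E)-7-iodo-3-methylocta-2,6-dien-1-yl]-2,5-dimethoxy-3-methylbenzene | I/C(C)=C/CC/C(C)=C/Cc1cc(OC)cc(C)c1OC | intermediate
17 | dimethyl (4S,5S)-2,2-dimethyl-1,3-dioxolane-4,5-dicarboxylate | CC1(C)O[C@H](C(=O)OC)[C@@H](C(=O)OC)O1 | starting material
18 | (4S,5S)-5-(methoxycarbonyl)-2,2-dimethyl-1,3-dioxolane-4-carboxylic acid | CC1(C)O[C@H](C(=O)O)[C@@H](C(=O)OC)O1 | intermediate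
19 | 4-(1,3-dioxoisoindolin-2-yl) 5-methyl (4S,5S)-2,2-dimethyl-1,3-dioxolane-4,5-dicarboxylate | CC1(C)O[C@H](C(=O)ON2C(=O)c3ccccc3C2=O)[C@@H](C(=O)OC)O1 | intermediate (not isolated)
20 | methyl (4S,5R)-5-[(2E,6E)-8-(2,5-dimethoxy-3-methylphenyl)-6-methylocta-2,6-dien-2-yl]-2,2-dimethyl-1,3-dioxolane-4-carboxylate | CC1(C)O[C@H](/C(C)=C/CC/C(C)=C/Cc2cc(OC)cc(C)c2OC)[C@@H](C(=O)OC)O1 | intermediate
21 | (4S,5R)-5-[(2E,6E)-8-(2,5-dimethoxy-3-methylphenyl)-6-methylocta-2,6-dien-2-yl]-2,2-dimethyl-1,3-dioxolane-4-carboxylic acid | CC1(C)O[C@H](/C(C)=C/CC/C(C)=C/Cc2cc(OC)cc(C)c2OC)[C@@H](C(=O)O)O1 | intermediate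
22 | 5-bromo-2-methylpent-2-ene | CC(C)=CCCBr | starting material
23 | 6-methylhept-5-en-1-yne | CC(C)=CCCC#C | intermediate
24 | [(1E)-2,6-dimethylhepta-1,5-dien-1-yl]dimethylalane | CC(C)=CCC/C(C)=C/[Al](C)C | intermediate (not isolated)
25 | (E)-1-iodo-2,6-dimethylhepta-1,5-diene | CC(C)=CCC/C(C)=C/I | intermediate
26 | 1,3-dioxoisoindolin-2-yl (4S,5R)-5-[(2E,6E)-8-(2,5-dimethoxy-3-methylphenyl)-6-methylocta-2,6-dien-2-yl]-2,2-dimethyl-1,3-dioxolane-4-carboxylate | CC1(C)O[C@H](/C(C)=C/CC/C(C)=C/Cc2cc(OC)cc(C)c2OC)[C@@H](C(=O)ON2C(=O)c3ccccc3C2=O)O1 | intermediate (not isolated)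
27 | (4R,5R)-4-[(2E,6E)-8-(2,5-dimethoxy-3-methylphenyl)-6-methylocta-2,6-dien-2-yl]-5-[(1E)-2,6-dimethylhepta-1,5-dien-1-yl]-2,2-dimethyl-1,3-dioxolane | CC1(C)O[C@H](/C(C)=C/CC/C(C)=C/Cc2cc(OC)cc(C)c2OC)[C@@H](/C=C(\C)CCC=C(C)C)O1 | intermediate
28 | 2-{(2E,6E)-7-[(4R,5R)-5-[(1E)-2,6-dimethylhepta-1,5-dien-1-yl]-2,2-dimethyl-1,3-dioxolan-4-yl]-3-methylocta-2,6-dien-1-yl}-6-methylcyclohexa-2,5-diene-1,4-dione | CC1(C)O[C@H](/C(C)=C/CC/C(C)=C/CC2=CC(=O)C=C(C)C2=O)[C@@H](/C=C(\C)CCC=C(C)C)O1 | intermediate
29 | 2-[(2E,6E,8R,9R,10E)-8,9-dihydroxy-3,7,11,15-tetramethylhexadeca-2,6,10,14-tetraen-1-yl]-6-methylcyclohexa-2,5-diene-1,4-dione | CC(C)=CCC/C(C)=C/[C@@H](O)[C@H](O)/C(C)=C/CC/C(C)=C/CC1=CC(=O)C=C(C)C1=O | target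

Total step count: 16. Longest linear sequence: 11 steps (steps 3, 4, 5, 6, 7, 8, 10, 11, 14, 15, 16).

Steps most likely to fail

Step 14. The C9′ radical may be reduced or dimerise at the cathode before nickel captures it, or the trans selectivity may erode under electrolysis. The fallback runs the coupling without electrodes, as a redox-neutral Negishi-type decarboxylative alkenylation. It sets out from iodide 25 and the isolated ester 26. Iodine–lithium exchange of 25 (t-BuLi, Et2O, −78 °C) and transmetalation with ZnCl2 should give [(1E)-2,6-dimethylhepta-1,5-dien-1-yl]zinc chloride F1. F1 is coupled with 26 under Ni(acac)2/2,2′-bipyridine in THF/DMF at room temperature, and the route is rejoined at 27.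

Step 10. Oxidative addition of the α-methyl-branched iodide 16 to nickel may be too slow to compete with reduction or dimerisation of the ester-substituted dioxolanyl radical. The fallback avoids the alkenyl halide and brings the alkenyl group in as a nucleophile. It sets out from alkyne 14: hydrozirconation as in step 8 gives 15, which is transmetalated with ZnCl2 (THF, 0 °C) to [(2E,6E)-8-(2,5-dimethoxy-3-methylphenyl)-6-methylocta-2,6-dien-2-yl]zinc chloride F2. F2 is coupled with the isolated ester 19 under Ni(acac)2/2,2′-bipyridine in THF/DMF, and the route is rejoined at 20.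

Step 16. Protic acid may ionise an allylic C–O bond of the bis-allylic diol (allylic transposition or elimination) in competition with ketal hydrolysis. The fallback removes the ketal before the oxidation by aprotic thioketal exchange and makes the last step a fluoride desilylation. It sets out from 27 and returns at 29:
- Ethane-1,2-dithiol with catalytic Zn(OTf)2 in CH2Cl2 at 0 °C should give (2E,6E,8R,9R,10E)-1-(2,5-dimethoxy-3-methylphenyl)-3,7,11,15-tetramethylhexadeca-2,6,10,14-tetraene-8,9-diol F3.
- TBSOTf/2,6-lutidine converts it into the 8,9-bis(tert-butyldimethylsilyl) ether F4.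
- CAN in MeCN/H2O at 0 °C oxidises the arene to the quinone bis(silyl) ether F5.
- HF·pyridine in THF/pyridine at 0 °C releases 29.

Further compounds
F1 | step 14 | [(1E)-2,6-dimethylhepta-1,5-dien-1-yl]zinc chloride | CC(C)=CCC/C(C)=C/[Zn]Cl
F2 | step 10 | [(2E,6E)-8-(2,5-dimethoxy-3-methylphenyl)-6-methylocta-2,6-dien-2-yl]zinc chloride | Cl[Zn]/C(C)=C/CC/C(C)=C/Cc1cc(OC)cc(C)c1OC
F3 | step 16 | (2E,6E,8R,9R,10E)-1-(2,5-dimethoxy-3-methylphenyl)-3,7,11,15-tetramethylhexadeca-2,6,10,14-tetraene-8,9-diol | CC(C)=CCC/C(C)=C/[C@@H](O)[C@H](O)/C(C)=C/CC/C(C)=C/Cc1cc(OC)cc(C)c1OC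
F4 | step 16 | 8,9-bis(tert-butyldimethylsilyl) ether of F3 | CC(C)=CCC/C(C)=C/[C@@H](O[Si](C)(C)C(C)(C)C)[C@H](O[Si](C)(C)C(C)(C)C)/C(C)=C/CC/C(C)=C/Cc1cc(OC)cc(C)c1OC
F5 | step 16 | 2-[(2E,6E,8R,9R,10E)-8,9-bis(tert-butyldimethylsilyloxy)-3,7,11,15-tetramethylhexadeca-2,6,10,14-tetraen-1-yl]-6-methylcyclohexa-2,5-diene-1,4-dione | CC(C)=CCC/C(C)=C/[C@@H](O[Si](C)(C)C(C)(C)C)[C@H](O[Si](C)(C)C(C)(C)C)/C(C)=C/CC/C(C)=C/CC1=CC(=O)C=C(C)C1=O
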